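## Retrosynthetic overview

1. Target 21 ⇐ alkene 20 (hydrogenation of C7=C8 sets C8) ⇐ aldehyde 18 (C10 formyl → C20 methyl).
2. 18 ⇐ enal 3 (ring A, dienophile C5=C10) + dienyl acetate 17 (diene C6=C7–C8=C9 carrying the finished tetrahydrofuran and lactone rings), joined by one enantioselective Diels–Alder reaction that closes ring B.
3. Enabling feature: ring B (C5–C6–C7–C8–C9–C10) has a cis C5–C10 fusion and carries AcO on C6 and the ether oxygen on C9 on the same face as H-5 and C20. This is the imprint of an endo [4+2] between a ring (Z)-alkene and an (E,E)-1,4-dioxygenated diene whose C9 is the enol-ether carbon of the tetrahydrofuran.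
4. 17 ⇐ iodo enol ether 14 (Suzuki–Miyaura coupling, then copper-mediated acetoxylation) ⇐ alkynol 13 (5-exo-dig iodoetherification) ⇐ α-keto ester 7 (catalytic asymmetric Mukaiyama aldol sets C13, then lactonisation).
5. Ring order: lactone ring, then tetrahydrofuran ring, then ring B last; ring A is bought as 2,2-dimethylcyclohexanone.

Key step: step 10

Remark on numbering: labdane numbering is used (C1–C10 decalin, C11–C16 side chain, C17 on C8, C18/C19 on C4, C20 on C10); the target is the cis-fused decalin with H-5, AcO-6, C17, O-9 and C20 on one face.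

Assumption: the (S)-oxazaborolidinium catalyst of step 10 is taken to expose the Re face at the formyl-bearing ring carbon of 3, as its formyl C–H···O binding model for 2-substituted enals implies; if the opposite sense is found, the (R)-catalyst is used and nothing else changes.

## Route

Step 1
Reactants: 1 2,2-dimethylcyclohexan-1-one
Product: 2 2-chloro-3,3-dimethylcyclohex-1-ene-1-carbaldehyde
Conditions: POCl3 (2.5 equiv), DMF (3 equiv), CH2Cl2, 0 → 45 °C; then aq. NaOAc
Reagents that add atoms: N,N-dimethylformamide O=CN(C)C; phosphoryl chloride O=P(Cl)(Cl)Cl; water O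
Why: Vilsmeier–Haack chloroformylation: the ketone can enolise only toward its single α-CH2, so the formyl group enters there and chloride replaces the activated carbonyl oxygen on the carbon next to the gem-dimethyl group; no stereocentre is formed.

Step 2
Reactants: 2 2-chloro-3,3-dimethylcyclohex-1-ene-1-carbaldehyde
Product: 3 3,3-dimethylcyclohex-1-ene-1-carbaldehyde
Conditions: Pd(OAc)2 (5 mol%), PPh3 (10 mol%), HCO2Na (2 equiv), DMF, 80 °C
Reagents that add atoms: none
Why: Palladium-catalysed formate hydrogenolysis of a vinylogous acyl chloride: zerovalent palladium inserts into the activated C–Cl bond, formate delivers hydride with loss of CO2, and reductive elimination should give the enal; no stereocentre is formed.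

Step 3
Reactants: 4 5-bromopent-2-yne; 5 di-tert-butyl oxalate
Product: 7 tert-butyl 2-oxohept-5-ynoate, via pent-3-yn-1-ylmagnesium bromide 6 (not isolated)
Conditions: Mg, THF, 25 °C; then 5 (2 equiv), THF, −78 °C; aq. NH4Cl
Reagents that add atoms: none
Why: Grignard mono-acylation of a dialkyl oxalate: the tetrahedral magnesium alkoxide is stable at −78 °C and collapses to the α-keto ester only on quench, so a second addition should not occur; no stereocentre is formed.

Step 4
Reactants: 8 S-tert-butyl ethanethioate
Product: 9 1-(tert-butylsulfanyl)-1-(trimethylsilyloxy)ethene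
Conditions: LiN(iPr)2, THF, −78 °C; then Me3SiCl, −78 → 0 °C
Reagents that add atoms: chlorotrimethylsilane C[Si](C)(C)Cl
Why: Kinetic lithium enolate formation and O-silylation of a thioester should give the silyl ketene thioacetal; no stereocentre is formed.

Step 5
Reactants: 7 tert-butyl 2-oxohept-5-ynoate; 9 1-(tert-butylsulfanyl)-1-(trimethylsilyloxy)ethene
Product: 11 tert-butyl (2R)-2-[2-(tert-butylsulfanyl)-2-oxoethyl]-2-hydroxyhept-5-ynoate, via silyl ether 10 (not isolated)
Conditions: [Cu((R,R)-tBu-box)](OTf)2 (10 mol%; tBu-box = 2,2'-(propane-2,2-diyl)bis(4-tert-butyl-4,5-dihydro-1,3-oxazole)), THF, −78 °C; then 1 M HCl, 0 °C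
Reagents that add atoms: none
Why: Catalytic enantioselective Mukaiyama aldol addition to a chelated α-keto ester: the keto ester binds the divalent copper centre through both carbonyl oxygens, one tert-butyl group of the ligand blocks one ketone face and the enol silane adds to the other, which sets C13 as (R); the (R,R)-ligand is the mirror image of the one that gives (S)-adducts from pyruvate esters.

Step 6
Reactants: 11 tert-butyl (2R)-2-[2-(tert-butylsulfanyl)-2-oxoethyl]-2-hydroxyhept-5-ynoate
Product: 13 (3R)-3-hydroxy-3-(pent-3-yn-1-yl)oxolan-2-one, via diol ester 12 (not isolated)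
Conditions: NaBH4, EtOH, 0 → 25 °C; then CF3CO2H, CH2Cl2, 25 °C
Reagents that add atoms: none
Why: Chemoselective borohydride reduction of the thioester in the presence of the hindered tert-butyl ester, followed by acid-mediated cleavage of the tert-butyl ester and 5-exo-trig lactonisation, should give the lactone ring; the quaternary C13 is not touched.

Step 7
Reactants: 13 (3R)-3-hydroxy-3-(pent-3-yn-1-yl)oxolan-2-one
Product: 14 (2E,5R)-2-(1-iodoethylidene)-1,7-dioxaspiro[4.4]nonan-6-one
Conditions: I2 (1.5 equiv), NaHCO3 (3 equiv), MeCN, 0 °C, dark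
Reagents that add atoms: iodine II
Why: Iodoetherification, 5-exo-dig: the tertiary hydroxyl attacks the iodonium-activated alkyne anti to iodine, which closes the tetrahydrofuran ring and fixes the enol ether geometry (O and I trans, hence O and CH3 cis).

Step 8
Reactants: 14 (2E,5R)-2-(1-iodoethylidene)-1,7-dioxaspiro[4.4]nonan-6-one; 15 (E)-1,2-bis(4,4,5,5-tetramethyl-1,3,2-dioxaborolan-2-yl)ethene
Product: 16 (2E,5R)-2-[(3E)-4-(4,4,5,5-tetramethyl-1,3,2-dioxaborolan-2-yl)but-3-en-2-ylidene]-1,7-dioxaspiro[4.4]nonan-6-one
Conditions: Pd(PPh3)4 (5 mol%), CsF (3 equiv), 15 (3 equiv), THF, 50 °C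
Reagents that add atoms: none
Why: Suzuki–Miyaura coupling of an alkenyl iodide with an alkenyl boronate proceeds with retention at both double bonds, and the excess of the bis-boronate should keep the second C–B bond for the next step; no stereocentre is formed.

Step 9
Reactants: 16 (2E,5R)-2-[(3E)-4-(4,4,5,5-tetramethyl-1,3,2-dioxaborolan-2-yl)but-3-en-2-ylidene]-1,7-dioxaspiro[4.4]nonan-6-one
Product: 17 (1E)-3-[(2E,5R)-6-oxo-1,7-dioxaspiro[4.4]nonan-2-ylidene]but-1-en-1-yl acetate
Conditions: Cu(OAc)2 (2 equiv), Et3N (2 equiv), 4 Å MS, MeCN, dry air, 25 °C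
Reagents that add atoms: copper diacetate CC(=O)[O-].CC(=O)[O-].[Cu+2]
Why: Chan–Lam-type oxidative C–O coupling: transmetalation of the alkenyl boronate to divalent copper, oxidation to trivalent copper and C–O reductive elimination with acetate should give the enol acetate with retention of the E geometry.

Step 10
Reactants: 3 3,3-dimethylcyclohex-1-ene-1-carbaldehyde; 17 (1E)-3-[(2E,5R)-6-oxo-1,7-dioxaspiro[4.4]nonan-2-ylidene]but-1-en-1-yl acetate
Product: 18 (5S,6S,9R,10S,13R)-6-acetoxy-9,13-epoxy-20-oxolabd-7-en-16,15-olide (cis-fused aldehyde adduct)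
Conditions: (S)-1-(2-methylphenyl)-3,3-diphenyltetrahydro-1H,3H-pyrrolo[1,2-c][1,3,2]oxazaborole (20 mol%), HNTf2 (18 mol%), CH2Cl2, −78 → −40 °C, 3 (1.5 equiv)
Reagents that add atoms: none
Why: The boron-bound, LUMO-lowered s-trans enal 3 and the electron-rich diene 17 should combine in a concerted but strongly asynchronous normal-demand [4+2] cycloaddition in which the C6–C5 bond runs ahead of the C9–C10 bond; the closest known reaction type is the oxazaborolidinium-catalysed Diels–Alder reaction of 2-substituted enals with 1-oxygenated 1,3-dienes. Ring B is the only ring closed, by intermolecular suprafacial addition of the C6=C7–C8=C9 diene across C5=C10, which leaves the C7=C8 alkene. C5 and C10 become cis because the dienophile is a ring (Z)-alkene, and C6 and C9 follow from the diene geometry (E-enol acetate, ether oxygen on the outside of the E-enol ether) together with the endo position of the formyl group, so that AcO-6, H-5, the C10 formyl group and O-9 end on one face; the absolute sense, and with it the relation of C9 to the existing C13, is set by the catalyst, which shields one face of the enal and overrides the weak facial bias of the diene. Regioselectivity is needed and is secured by the alkyl enol ether oxygen on C9, the dominant donor, which makes C6 the nucleophilic terminus that bonds to the β-carbon C5, while the acetoxy group is only a weak donor. Endo selectivity is needed and is secured because the exo mode would push ring A with its C4 gem-dimethyl group under the diene. The steric cost of the inside C11H2 group and of the two adjacent fully substituted carbons C9 and C10 is met by the high nucleophilicity of the diene and the cationic activation of the aldehyde.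

Step 11
Reactants: 18 (5S,6S,9R,10S,13R)-6-acetoxy-9,13-epoxy-20-oxolabd-7-en-16,15-olide
Product: 20 (5S,6S,9R,10R,13R)-6-acetoxy-9,13-epoxylabd-7-en-16,15-olide, via tosylhydrazone 19 (not isolated)
Conditions: TsNHNH2, EtOH, 50 °C; then catecholborane, CHCl3, 0 °C; NaOAc·3H2O, reflux
Reagents that add atoms: none
Why: Caglioti-type reduction: the aldehyde tosylhydrazone is reduced at C=N by catecholborane and acetate then triggers loss of sulfinate and N2, which should turn the C10 formyl group into the C20 methyl group under conditions that spare acetate, lactone and alkene; no stereocentre changes.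

Step 12
Reactants: 20 (5S,6S,9R,10R,13R)-6-acetoxy-9,13-epoxylabd-7-en-16,15-olide
Product: 21 (5S,6S,8R,9R,10R,13R)-6-acetoxy-9,13-epoxylabdan-16,15-olide (target)
Conditions: Mn(dpm)3 (10 mol%; dpm = 2,2,6,6-tetramethylheptane-3,5-dionate), PhSiH3 (1.5 equiv), tBuOOH (1.5 equiv), iPrOH, 25 °C
Reagents that add atoms: none
Why: Metal-hydride hydrogen-atom-transfer hydrogenation: a hydrogen atom adds to C7 to give the tertiary C8 radical, which should take the second hydrogen atom along the axial direction of the chair so that C17 ends equatorial (8R), the strongly favoured arrangement because the C8 epimer would place C17 syn-axial to C1; the radical pathway leaves acetate, ether and lactone alone.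

## Compound list

1 | 2,2-dimethylcyclohexan-1-one | CC1(C)CCCCC1=O | starting material
2 | 2-chloro-3,3-dimethylcyclohex-1-ene-1-carbaldehyde | O=CC1=C(Cl)C(C)(C)CCC1 | intermediate
3 | 3,3-dimethylcyclohex-1-ene-1-carbaldehyde | O=CC1=CC(C)(C)CCC1 | intermediate
4 | 5-bromopent-2-yne | CC#CCCBr | starting material
5 | di-tert-butyl oxalate | CC(C)(C)OC(=O)C(=O)OC(C)(C)C | starting material
6 | pent-3-yn-1-ylmagnesium bromide | CC#CCC[Mg]Br | intermediate (not isolated)
7 | tert-butyl 2-oxohept-5-ynoate | CC#CCCC(=O)C(=O)OC(C)(C)C | intermediate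
8 | S-tert-butyl ethanethioate | CC(=O)SC(C)(C)C | starting material
9 | 1-(tert-butylsulfanyl)-1-(trimethylsilyloxy)ethene | C=C(O[Si](C)(C)C)SC(C)(C)C | intermediate
10 | tert-butyl (2R)-2-[2-(tert-butylsulfanyl)-2-oxoethyl]-2-(trimethylsilyloxy)hept-5-ynoate | CC#CCC[C@@](O[Si](C)(C)C)(CC(=O)SC(C)(C)C)C(=O)OC(C)(C)C | intermediate (not isolated)
11 | tert-butyl (2R)-2-[2-(tert-butylsulfanyl)-2-oxoethyl]-2-hydroxyhept-5-ynoate | CC#CCC[C@@](O)(CC(=O)SC(C)(C)C)C(=O)OC(C)(C)C | intermediate
12 | tert-butyl (2R)-2-hydroxy-2-(2-hydroxyethyl)hept-5-ynoate | CC#CCC[C@@](O)(CCO)C(=O)OC(C)(C)C | intermediate (not isolated)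
13 | (3R)-3-hydroxy-3-(pent-3-yn-1-yl)oxolan-2-one | CC#CCC[C@@]1(O)CCOC1=O | intermediate
14 | (2E,5R)-2-(1-iodoethylidene)-1,7-dioxaspiro[4.4]nonan-6-one | C/C(I)=C1\O[C@@]2(CCOC2=O)CC1 | intermediate
15 | (E)-1,2-bis(4,4,5,5-tetramethyl-1,3,2-dioxaborolan-2-yl)ethene | CC1(C)OB(/C=C/B2OC(C)(C)C(C)(C)O2)OC1(C)C | starting material
16 | (2E,5R)-2-[(3E)-4-(4,4,5,5-tetramethyl-1,3,2-dioxaborolan-2-yl)but-3-en-2-ylidene]-1,7-dioxaspiro[4.4]nonan-6-one | C/C(/C=C/B1OC(C)(C)C(C)(C)O1)=C1\O[C@@]2(CCOC2=O)CC1 | intermediate
17 | (1E)-3-[(2E,5R)-6-oxo-1,7-dioxaspiro[4.4]nonan-2-ylidene]but-1-en-1-yl acetate | CC(=O)O/C=C/C(C)=C1/O[C@@]2(CCOC2=O)CC1 | intermediate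
18 | (5S,6S,9R,10S,13R)-6-acetoxy-9,13-epoxy-20-oxolabd-7-en-16,15-olide | CC(=O)O[C@H]1C=C(C)[C@]2(CC[C@]3(CCOC3=O)O2)[C@]2(C=O)CCCC(C)(C)[C@H]12 | intermediate
19 | (E)-N-tosylhydrazone of aldehyde 18 | CC(=O)O[C@H]1C=C(C)[C@]2(CC[C@]3(CCOC3=O)O2)[C@]2(/C=N/NS(=O)(=O)c3ccc(C)cc3)CCCC(C)(C)[C@H]12 | intermediate (not isolated)
20 | (5S,6S,9R,10R,13R)-6-acetoxy-9,13-epoxylabd-7-en-16,15-olide | CC(=O)O[C@H]1C=C(C)[C@]2(CC[C@]3(CCOC3=O)O2)[C@]2(C)CCCC(C)(C)[C@H]12 | intermediate
21 | (5S,6S,8R,9R,10R,13R)-6-acetoxy-9,13-epoxylabdan-16,15-olide | CC(=O)O[C@H]1C[C@@H](C)[C@]2(CC[C@]3(CCOC3=O)O2)[C@]2(C)CCCC(C)(C)[C@H]12 | target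

## Step count and risks

Total step count: 12.
Longest linear sequence: 9 steps (steps 3, 5, 6, 7, 8, 9, 10, 11 and 12, from 5-bromopent-2-yne).

Steps most likely to fail:

Step 10. The cycloaddition may not start because of the inside C11H2 group and the two adjacent fully substituted carbons, may stop after the first C–C bond as an open-chain Michael-type adduct, or may lose facial selectivity. The fallback replaces Lewis-acid catalysis of the free aldehyde by an ionic Diels–Alder reaction; it sets out from 3 and 17 and comes back at 18. Aldehyde 3 is converted with ethane-1,2-diol and pyridinium p-toluenesulfonate (benzene, reflux, water removal) into 2-(3,3-dimethylcyclohex-1-en-1-yl)-1,3-dioxolane F1. F1 and 17 are combined with Me3SiOTf (10 mol%) in CH2Cl2 at −78 °C, where the ring-opened alkoxy-allyl cation is a much stronger dienophile than the aldehyde, to give the ethylene acetal of aldehyde 18 F2. As no chiral catalyst is present, the two facial isomers relative to C13 would have to be separated by chromatography. Pyridinium p-toluenesulfonate in wet acetone then returns 18.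

Step 12. The second hydrogen atom may be delivered to the wrong face of the C8 radical, which would leave C17 axial. The fallback puts C8 under thermodynamic control through a C7 ketone; it sets out from 20 and comes back at 21. Hydroboration–oxidation (BH3·SMe2, THF, 0 °C; NaBO3·4H2O) gives the 7-hydroxy derivative of 21 F3 with undefined C7 and C8 configuration. Dess–Martin periodinane, then 1,8-diazabicyclo[5.4.0]undec-7-ene in toluene, gives the 7-oxo derivative of 21 F4, in which C8 equilibrates through the enol to the equatorial C17 epimer. Ethane-1,2-dithiol with BF3·OEt2 gives the 1,3-dithiolane of F4 F5, and Raney Ni in refluxing EtOH removes the sulfur to give 21.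

Step 9. Protodeboronation or oxidative breakdown of the electron-rich dienyl boronate may outrun the C–O coupling. The fallback replaces the copper coupling by oxidation and enol acetylation; it sets out from 16 and comes back at 17. NaBO3·4H2O (THF–H2O, 0 °C) oxidises the C–B bond to the β,γ-unsaturated aldehyde 3-[(2E,5R)-6-oxo-1,7-dioxaspiro[4.4]nonan-2-ylidene]butanal F6. Ac2O, Et3N and 4-(dimethylamino)pyridine (CH2Cl2, 0 °C) then acylate the conjugated dienolate on oxygen without touching the enol ether geometry; the E/Z mixture at the new enol acetate would be separated and only the E isomer 17 carried on.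

Further compounds
F1 | step 10 | 2-(3,3-dimethylcyclohex-1-en-1-yl)-1,3-dioxolane | CC1(C)CCCC(=C1)C1OCCO1
F2 | step 10 | ethylene acetal (1,3-dioxolane) of aldehyde 18 | CC(=O)O[C@H]1C=C(C)[C@]2(CC[C@]3(CCOC3=O)O2)[C@]2(C3OCCO3)CCCC(C)(C)[C@H]12
F3 | step 12 | 7-hydroxy derivative of 21 (C7 and C8 configuration not defined) | CC(=O)O[C@H]1C(O)C(C)[C@]2(CC[C@]3(CCOC3=O)O2)[C@]2(C)CCCC(C)(C)[C@H]12
F4 | step 12 | 7-oxo derivative of 21 (C17 equatorial, spatial arrangement of 21 at all centres) | CC(=O)O[C@H]1C(=O)[C@@H](C)[C@]2(CC[C@]3(CCOC3=O)O2)[C@]2(C)CCCC(C)(C)[C@H]12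
F5 | step 12 | 1,3-dithiolane of ketone F4 | CC(=O)O[C@H]1C4(SCCS4)[C@@H](C)[C@]2(CC[C@]3(CCOC3=O)O2)[C@]2(C)CCCC(C)(C)[C@H]12
F6 | step 9 | 3-[(2E,5R)-6-oxo-1,7-dioxaspiro[4.4]nonan-2-ylidene]butanal | C/C(CC=O)=C1\O[C@@]2(CCOC2=O)CC1
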